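**Retrosynthetic overview**
1. Target 25 ⇐ cation exchange, hydrogenolysis, sulfation and desilylation of flavone 21, in which O7 and O4' are silylated, O3 and O3' benzylated, and O5 is free and chelated.
2. Ring A (C4a, C5–C8, C8a) is formed last, from pyranonyl diazoketone 11 and siloxyacetylene 16 in one photochemical Wolff / [2+2] / 4π / 6π cascade (bonds C8–C8a, C5–C6, C7–C8, C4a–C5).
3. Feature used: ring C (O1, C2, C3–O, C4=O, C4a, C8a) is the 5-hydroxy-4-pyranone nucleus of kojic acid, and the meta oxygens of ring A come from the ketene carbonyl (O5) and the ynol ether oxygen (O7), so they are formed already differentiated.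
4. 11 ⇐ acid 9 ⇐ Suzuki coupling of 6-bromo-5-benzyloxy kojic alcohol 3 with arylboronate 7 (ring B, from 2-(benzyloxy)phenol).
5. 16 ⇐ lithium ethynolate made by ester homologation of ethyl formate, silylated on oxygen; an alkyl ynol ether offers no practical path to the O-silyl ynol ether.

Key step: step 10

Remark: the target is achiral, so no stereocentre has to be set; the free bis(hydrogen sulfate) is liberated only in the last step, because aryl hydrogen sulfates hydrolyse in their own acid.

**Route**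

Step 1
Reactants: 1 kojic acid
Product: 2 6-bromokojic acid (2-bromo-3-hydroxy-6-(hydroxymethyl)-4H-pyran-4-one)
Conditions: NBS (1.05 equiv), DMF, 0 °C to rt
Reagents that add atoms: N-bromosuccinimide, O=C1CCC(=O)N1Br
Why: Electrophilic bromination of the enolic pyranone should occur at C6, the only position ortho to the enolic hydroxyl and the same carbon that reacts in Mannich and aldol reactions of kojic acid.

Step 2
Reactants: 2 6-bromokojic acid
Product: 3 3-(benzyloxy)-2-bromo-6-(hydroxymethyl)-4H-pyran-4-one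
Conditions: BnBr (1.1 equiv), K2CO3, DMF, rt
Reagents that add atoms: benzyl bromide, BrCc1ccccc1
Why: Williamson alkylation of the acidic enolic hydroxyl; carbonate does not ionise the primary alcohol, so only the ring oxygen should be benzylated.

Step 3
Reactants: 4 2-(benzyloxy)phenol
Product: 5 2-(benzyloxy)-4-bromophenol
Conditions: NBS (1.0 equiv), MeCN, −10 to 0 °C
Reagents that add atoms: N-bromosuccinimide, O=C1CCC(=O)N1Br
Why: Electrophilic aromatic bromination directed para to the free hydroxyl, the stronger donor, as in the bromination of guaiacol to 4-bromoguaiacol.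

Step 4
Reactants: 5 2-(benzyloxy)-4-bromophenol
Product: 6 [2-(benzyloxy)-4-bromophenoxy]triisopropylsilane
Conditions: TIPSCl, imidazole, DMF, rt
Reagents that add atoms: triisopropylsilyl chloride, CC(C)[Si](Cl)(C(C)C)C(C)C
Why: Standard imidazole-promoted silylation of a phenol; the bulky TIPS ether is chosen to survive the borylation, the coupling and the oxidation.

Step 5
Reactants: 6 [2-(benzyloxy)-4-bromophenoxy]triisopropylsilane
Product: 7 2-[3-(benzyloxy)-4-(triisopropylsilyloxy)phenyl]-4,4,5,5-tetramethyl-1,3,2-dioxaborolane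
Conditions: B2pin2, Pd(dppf)Cl2 (cat.), KOAc, dioxane, 85 °C
Reagents that add atoms: bis(pinacolato)diboron, CC1(C)OB(OC1(C)C)B1OC(C)(C)C(C)(C)O1
Why: Miyaura borylation of an aryl bromide under weakly basic acetate conditions that leave the aryl silyl ether and the benzyl ether intact.

Step 6
Reactants: 3 3-(benzyloxy)-2-bromo-6-(hydroxymethyl)-4H-pyran-4-one; 7 arylboronate
Product: 8 5-(benzyloxy)-6-[3-(benzyloxy)-4-(triisopropylsilyloxy)phenyl]-2-(hydroxymethyl)-4H-pyran-4-one
Conditions: Pd(OAc)2/SPhos (cat.), K3PO4, toluene/H2O 10:1, 60 °C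
Reagents that add atoms: none
Why: Suzuki–Miyaura coupling; the C–Br bond is a vinylogous acyl bromide and should add to palladium easily, and the mild phosphate base and moderate temperature are chosen to keep the aryl TIPS ether.

Step 7
Reactants: 8 pyranone alcohol
Product: 9 5-(benzyloxy)-6-[3-(benzyloxy)-4-(triisopropylsilyloxy)phenyl]-4-oxo-4H-pyran-2-carboxylic acid
Conditions: TEMPO (0.2 equiv), PhI(OAc)2 (2.5 equiv), MeCN/H2O 1:1, rt
Reagents that add atoms: water, O
Why: Oxoammonium (TEMPO/BAIB) oxidation of the activated primary alcohol to the aldehyde, whose hydrate is oxidised on to the acid, under near-neutral conditions that spare the silyl and benzyl ethers.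

Step 8
Reactants: 9 pyranone carboxylic acid
Product: 11 5-(benzyloxy)-6-[3-(benzyloxy)-4-(triisopropylsilyloxy)phenyl]-2-(diazoacetyl)-4H-pyran-4-one, via mixed carbonic anhydride 10 (not isolated)
Conditions: i-BuOCOCl, N-methylmorpholine, THF, −15 °C; then CH2N2 (Et2O, 3 equiv), 0 °C, short contact; AcOH quench
Reagents that add atoms: isobutyl chloroformate, CC(C)COC(Cl)=O (carried by 10 only); diazomethane, C=[N+]=[N-]
Why: Acylation of diazomethane by a mixed anhydride (first stage of the Arndt–Eistert sequence); no acidic OH is present to be methylated, and low temperature and short contact are meant to keep diazomethane from adding to the pyranone C=C.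

Step 9
Reactants: 12 ethyl formate; 13 triisopropylsilyl triflate
Product: 16 (triisopropylsilyloxy)acetylene, via lithium 2,2-dibromoethenolate 14 (not isolated), via lithium ethynolate 15 (not isolated)
Conditions: CH2Br2, LiTMP (2 equiv), THF, −78 °C; n-BuLi, −78 to 0 °C; then 13, −78 °C to rt; rapid filtration through Et3N-deactivated silica
Reagents that add atoms: dibromomethane, BrCBr; lithium 2,2,6,6-tetramethylpiperidide, [Li]N1C(C)(C)CCCC1(C)C (lithium of 14 and 15 only)
Why: Kowalski ester homologation applied to a formate: LiCHBr2 adds to the ester, base gives dibromo enolate 14, Br/Li exchange gives a carbenoid that rearranges by 1,2-hydride shift to ynolate 15, and the bulky silyl triflate should silylate it on oxygen.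

Step 10
Reactants: 11 pyranonyl diazoketone; 16 (triisopropylsilyloxy)acetylene (3 equiv)
Product: 21 3,3'-di-O-benzyl-7,4'-bis-O-(triisopropylsilyl)quercetin, via pyranonylketene 17 (not isolated), via siloxycyclobutenone 18 (not isolated), via dienylketene 19 (not isolated), via cyclohexadienone 20 (not isolated)
Conditions: hν (440–450 nm LED), degassed ClCH2CH2Cl, rt until 11 is consumed; then 80 °C
Reagents that add atoms: none
Why: Irradiation in the n→π* band of the diazoketone expels N2 with 1,2-shift of the pyranonyl carbon C8a onto the diazo carbon (photochemical Wolff rearrangement, C8–C8a) to give ketene 17, which the ynol ether 16 traps in a [2+2] cycloaddition (C5–C6 and C7–C8) to give cyclobutenone 18. Warming opens 18 by reversible 4π electrocyclic cleavage of the C5–C8 bond to dienylketene 19, whose ketene carbon closes onto C4a in a thermal disrotatory 6π electrocyclisation (C4a–C5), and dienone 20 tautomerises to the chelated phenol 21; ring A is thus closed by a 6π electrocyclisation across the C8a=C4a bond of the pyranone. The closest known reaction is the diazoketone variant of the Danheiser benzannulation of aryl, heteroaryl and alkenyl diazoketones with triisopropylsilyl ynol ethers. The step needs the [2+2] regiochemistry in which the nucleophilic CH terminus of 16 bonds to the ketene carbonyl carbon; the oxygen-polarised alkyne secures it and places the silyloxy group at C7, meta to the new C5 hydroxyl. The site of ring closure is fixed because C8a carries the ring oxygen on its other side, so C4a–H is the only carbon terminus, and the reversible ring opening lets 19 reach the geometry needed for closure. No stereocentre is formed, and visible light is used so that the diazoketone is excited and the 3-benzyloxy-2-arylpyranone chromophore is not.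

Step 11
Reactants: 21 3,3'-di-O-benzyl-7,4'-bis-O-(triisopropylsilyl)quercetin
Product: 22 3,3'-di-O-benzylquercetin (3-(benzyloxy)-2-[3-(benzyloxy)-4-hydroxyphenyl]-5,7-dihydroxy-4H-chromen-4-one)
Conditions: TBAF (2.4 equiv), AcOH (2.4 equiv), THF, 0 °C
Reagents that add atoms: none
Why: Fluoride-induced cleavage of both aryl silyl ethers; the benzyl ethers are inert and the acetic acid buffer keeps the electron-rich phenols protonated.

Step 12
Reactants: 22 3,3'-di-O-benzylquercetin
Product: 23 disodium 3,3'-di-O-benzylquercetin 7,4'-bis(sulfate)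
Conditions: SO3·pyridine (8 equiv), pyridine, 40 °C; then aq. NaHCO3 to pH 8; C18 or Sephadex LH-20
Reagents that add atoms: sulfur trioxide–pyridine complex, O=S(=O)([O-])[n+]1ccccc1; sodium hydrogen carbonate, [Na+].OC(=O)[O-]
Why: O-Sulfonation of phenols with a sulfur trioxide–amine complex; O3 and O3' are blocked, and the 5-hydroxyl, hydrogen-bonded to the C4 carbonyl, is the hydroxyl that generally stays free in flavonoid sulfations.

Step 13
Reactants: 23 disodium 3,3'-di-O-benzylquercetin 7,4'-bis(sulfate)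
Product: 24 disodium quercetin 7,4'-bis(sulfate)
Conditions: H2 (1 atm), 10% Pd/C, MeOH/H2O 4:1 (pH about 7), rt
Reagents that add atoms: none
Why: Catalytic hydrogenolysis of the two benzyl ethers at neutral pH, under which aryl sulfate salts are stable and the flavonol C2=C3 bond should not be reduced.

Step 14
Reactants: 24 disodium quercetin 7,4'-bis(sulfate)
Product: 25 3',5-dihydroxy-4',7-bis(sulfooxy)flavonol (quercetin 7,4'-bis(hydrogen sulfate))
Conditions: Dowex 50WX8 (H+ form), H2O, 0–5 °C; immediate freeze-drying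
Reagents that add atoms: none
Why: Cation exchange of sodium for protons on a sulfonic acid resin gives the free acid without added mineral acid; cold, brief handling limits hydrolysis of the sulfate esters.

**Compound list**
1 | kojic acid | O=c1cc(CO)occ1O | starting material
2 | 6-bromokojic acid | O=c1cc(CO)oc(Br)c1O | intermediate
3 | 3-(benzyloxy)-2-bromo-6-(hydroxymethyl)-4H-pyran-4-one | O=c1cc(CO)oc(Br)c1OCc1ccccc1 | intermediate
4 | 2-(benzyloxy)phenol | Oc1ccccc1OCc1ccccc1 | starting material
5 | 2-(benzyloxy)-4-bromophenol | Oc1ccc(Br)cc1OCc1ccccc1 | intermediate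
6 | [2-(benzyloxy)-4-bromophenoxy]triisopropylsilane | CC(C)[Si](Oc1ccc(Br)cc1OCc1ccccc1)(C(C)C)C(C)C | intermediate
7 | 2-[3-(benzyloxy)-4-(triisopropylsilyloxy)phenyl]-4,4,5,5-tetramethyl-1,3,2-dioxaborolane | CC(C)[Si](Oc1ccc(B2OC(C)(C)C(C)(C)O2)cc1OCc1ccccc1)(C(C)C)C(C)C | intermediate
8 | 5-(benzyloxy)-6-[3-(benzyloxy)-4-(triisopropylsilyloxy)phenyl]-2-(hydroxymethyl)-4H-pyran-4-one | OCc1cc(=O)c(OCc2ccccc2)c(-c2ccc(O[Si](C(C)C)(C(C)C)C(C)C)c(OCc3ccccc3)c2)o1 | intermediate
9 | 5-(benzyloxy)-6-[3-(benzyloxy)-4-(triisopropylsilyloxy)phenyl]-4-oxo-4H-pyran-2-carboxylic acid | OC(=O)c1cc(=O)c(OCc2ccccc2)c(-c2ccc(O[Si](C(C)C)(C(C)C)C(C)C)c(OCc3ccccc3)c2)o1 | intermediate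
10 | isobutyl carbonic anhydride of acid 9 (not isolated) | CC(C)COC(=O)OC(=O)c1cc(=O)c(OCc2ccccc2)c(-c2ccc(O[Si](C(C)C)(C(C)C)C(C)C)c(OCc3ccccc3)c2)o1 | intermediate
11 | 5-(benzyloxy)-6-[3-(benzyloxy)-4-(triisopropylsilyloxy)phenyl]-2-(diazoacetyl)-4H-pyran-4-one | [N-]=[N+]=CC(=O)c1cc(=O)c(OCc2ccccc2)c(-c2ccc(O[Si](C(C)C)(C(C)C)C(C)C)c(OCc3ccccc3)c2)o1 | intermediate
12 | ethyl formate | CCOC=O | starting material
13 | triisopropylsilyl triflate | CC(C)[Si](C(C)C)(C(C)C)OS(=O)(=O)C(F)(F)F | starting material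
14 | lithium 2,2-dibromoethenolate (not isolated) | [Li+].[O-]C=C(Br)Br | intermediate
15 | lithium ethynolate (not isolated) | [Li+].[O-]C#C | intermediate
16 | (triisopropylsilyloxy)acetylene | C#CO[Si](C(C)C)(C(C)C)C(C)C | intermediate
17 | pyranonylketene from Wolff rearrangement (not isolated) | O=C=Cc1cc(=O)c(OCc2ccccc2)c(-c2ccc(O[Si](C(C)C)(C(C)C)C(C)C)c(OCc3ccccc3)c2)o1 | intermediate
18 | 4-(pyranonyl)-3-(triisopropylsilyloxy)cyclobut-2-en-1-one, racemic (not isolated) | O=C1C=C(O[Si](C(C)C)(C(C)C)C(C)C)C1c1cc(=O)c(OCc2ccccc2)c(-c2ccc(O[Si](C(C)C)(C(C)C)C(C)C)c(OCc3ccccc3)c2)o1 | intermediate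
19 | dienylketene with ketene chain and pyranonyl group cis on C7=C8 (not isolated) | O=C=C/C(O[Si](C(C)C)(C(C)C)C(C)C)=C\c1cc(=O)c(OCc2ccccc2)c(-c2ccc(O[Si](C(C)C)(C(C)C)C(C)C)c(OCc3ccccc3)c2)o1 | intermediate
20 | 4a-H cyclohexadienone tautomer of 21, racemic (not isolated) | O=C1C=C(O[Si](C(C)C)(C(C)C)C(C)C)C=C2OC(-c3ccc(O[Si](C(C)C)(C(C)C)C(C)C)c(OCc4ccccc4)c3)=C(OCc3ccccc3)C(=O)C12 | intermediate
21 | 3,3'-di-O-benzyl-7,4'-bis-O-(triisopropylsilyl)quercetin | O=c1c(OCc2ccccc2)c(-c2ccc(O[Si](C(C)C)(C(C)C)C(C)C)c(OCc3ccccc3)c2)oc2cc(O[Si](C(C)C)(C(C)C)C(C)C)cc(O)c12 | intermediate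
22 | 3,3'-di-O-benzylquercetin | O=c1c(OCc2ccccc2)c(-c2ccc(O)c(OCc3ccccc3)c2)oc2cc(O)cc(O)c12 | intermediate
23 | disodium 3,3'-di-O-benzylquercetin 7,4'-bis(sulfate) | [Na+].[Na+].O=c1c(OCc2ccccc2)c(-c2ccc(OS(=O)(=O)[O-])c(OCc3ccccc3)c2)oc2cc(OS(=O)(=O)[O-])cc(O)c12 | intermediate
24 | disodium quercetin 7,4'-bis(sulfate) | [Na+].[Na+].O=c1c(O)c(-c2ccc(OS(=O)(=O)[O-])c(O)c2)oc2cc(OS(=O)(=O)[O-])cc(O)c12 | intermediate
25 | 3',5-dihydroxy-4',7-bis(sulfooxy)flavonol | O=c1c(O)c(-c2ccc(OS(=O)(=O)O)c(O)c2)oc2cc(OS(=O)(=O)O)cc(O)c12 | target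

**Step count and risks**

Total step count: 14. Longest linear sequence: 11 steps (from 2-(benzyloxy)phenol 4 to 25: steps 3, 4, 5, 6, 7, 8, 10, 11, 12, 13, 14).

Steps most likely to fail:

1. Step 10. The 3-benzyloxy-2-arylpyranone may undergo its own photochemistry (hydrogen abstraction from the benzylic OCH2, ring contraction of the pyranone) if it absorbs at the wavelength used. The ketene may also dimerise or be intercepted before the cycloaddition, or the dienylketene may fail to close onto the pyranone C=C. The fallback builds the flavone by a Baker–Venkataraman sequence; it sets out from bromophenol 5 and returns at 22.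
 - Bromophenol 5 is protected (MOMCl, i-Pr2NEt) to give 2-(benzyloxy)-4-bromo-1-(methoxymethoxy)benzene F1.
 - Bromine–lithium exchange and carboxylation (n-BuLi, then CO2) give 3-(benzyloxy)-4-(methoxymethoxy)benzoic acid F2.
 - Separately, Hoesch acylation of phloroglucinol with benzyloxyacetonitrile (ZnCl2, HCl, then hydrolysis) gives 2-(benzyloxy)-1-(2,4,6-trihydroxyphenyl)ethan-1-one F3.
 - MOMCl and i-Pr2NEt convert F3 into 2-(benzyloxy)-1-[2-hydroxy-4,6-bis(methoxymethoxy)phenyl]ethan-1-one F4, the chelated hydroxyl staying free.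
 - Esterification of F4 with F2 (EDC, DMAP) gives 2-[2-(benzyloxy)acetyl]-3,5-bis(methoxymethoxy)phenyl 3-(benzyloxy)-4-(methoxymethoxy)benzoate F5.
 - Baker–Venkataraman acyl migration (LiHMDS, THF) gives 2-(benzyloxy)-1-[3-(benzyloxy)-4-(methoxymethoxy)phenyl]-3-[2-hydroxy-4,6-bis(methoxymethoxy)phenyl]propane-1,3-dione F6.
 - HCl in MeOH cyclodehydrates F6 and removes the three MOM groups to give 3,3'-di-O-benzylquercetin 22.

2. Step 9. Dibromomethyllithium may add twice to the very reactive formate, and the ynolate may be deprotonated further and then silylated on both carbon and oxygen, so that little mono-O-silyl ynol ether is isolated. The fallback generates the same ynolate by fragmentation of a heterocycle. It sets out from triisopropylsilyl triflate 13 and commercial 3-phenylisoxazole. n-BuLi in THF at −78 °C should give 5-lithio-3-phenylisoxazole F7, which on warming to about −30 °C fragments into benzonitrile and lithium ethynolate 15. O-Silylation with 13 returns to the route at 16.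

3. Step 8. Diazomethane may add as a 1,3-dipole across the electron-poor C=C bond of the pyranone that is flanked by two carbonyl groups, so pyrazoline formation competes with acylation. The fallback avoids diazomethane by detrifluoroacetylative diazo transfer; it sets out from acid 9 and returns at 11.
 - Acid 9 is coupled with N,O-dimethylhydroxylamine (EDC, HOBt) to give N-methoxy-N-methyl-5-(benzyloxy)-6-[3-(benzyloxy)-4-(triisopropylsilyloxy)phenyl]-4-oxo-4H-pyran-2-carboxamide F8.
 - MeMgBr at −78 °C gives 2-acetyl-5-(benzyloxy)-6-[3-(benzyloxy)-4-(triisopropylsilyloxy)phenyl]-4H-pyran-4-one F9.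
 - LiHMDS and 2,2,2-trifluoroethyl trifluoroacetate give 5-(benzyloxy)-6-[3-(benzyloxy)-4-(triisopropylsilyloxy)phenyl]-2-(4,4,4-trifluoro-3-oxobutanoyl)-4H-pyran-4-one F10.
 - Methanesulfonyl azide, Et3N and water in MeCN transfer the diazo group with loss of the trifluoroacetyl group to give diazoketone 11.

**Further compounds**
F1 | step 10 | 2-(benzyloxy)-4-bromo-1-(methoxymethoxy)benzene | COCOc1ccc(Br)cc1OCc1ccccc1
F2 | step 10 | 3-(benzyloxy)-4-(methoxymethoxy)benzoic acid | COCOc1ccc(C(=O)O)cc1OCc1ccccc1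
F3 | step 10 | 2-(benzyloxy)-1-(2,4,6-trihydroxyphenyl)ethan-1-one | O=C(COCc1ccccc1)c1c(O)cc(O)cc1O
F4 | step 10 | 2-(benzyloxy)-1-[2-hydroxy-4,6-bis(methoxymethoxy)phenyl]ethan-1-one | COCOc1cc(O)c(C(=O)COCc2ccccc2)c(OCOC)c1
F5 | step 10 | 2-[2-(benzyloxy)acetyl]-3,5-bis(methoxymethoxy)phenyl 3-(benzyloxy)-4-(methoxymethoxy)benzoate | COCOc1cc(OC(=O)c2ccc(OCOC)c(OCc3ccccc3)c2)c(C(=O)COCc2ccccc2)c(OCOC)c1
F6 | step 10 | 2-(benzyloxy)-1-[3-(benzyloxy)-4-(methoxymethoxy)phenyl]-3-[2-hydroxy-4,6-bis(methoxymethoxy)phenyl]propane-1,3-dione | COCOc1cc(O)c(C(=O)C(OCc2ccccc2)C(=O)c2ccc(OCOC)c(OCc3ccccc3)c2)c(OCOC)c1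
F7 | step 9 | 5-lithio-3-phenylisoxazole | [Li]c1cc(-c2ccccc2)no1
F8 | step 8 | N-methoxy-N-methyl-5-(benzyloxy)-6-[3-(benzyloxy)-4-(triisopropylsilyloxy)phenyl]-4-oxo-4H-pyran-2-carboxamide | CON(C)C(=O)c1cc(=O)c(OCc2ccccc2)c(-c2ccc(O[Si](C(C)C)(C(C)C)C(C)C)c(OCc3ccccc3)c2)o1
F9 | step 8 | 2-acetyl-5-(benzyloxy)-6-[3-(benzyloxy)-4-(triisopropylsilyloxy)phenyl]-4H-pyran-4-one | CC(=O)c1cc(=O)c(OCc2ccccc2)c(-c2ccc(O[Si](C(C)C)(C(C)C)C(C)C)c(OCc3ccccc3)c2)o1
F10 | step 8 | 5-(benzyloxy)-6-[3-(benzyloxy)-4-(triisopropylsilyloxy)phenyl]-2-(4,4,4-trifluoro-3-oxobutanoyl)-4H-pyran-4-one | O=C(CC(=O)C(F)(F)F)c1cc(=O)c(OCc2ccccc2)c(-c2ccc(O[Si](C(C)C)(C(C)C)C(C)C)c(OCc3ccccc3)c2)o1
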